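| flask | left-handed substrate | right-handed substrate | solid reagent | remark | time |
|---|---|---|---|---|---|
| larch | 0.050 M | 0.050 M | 0.22 M | run made earlier |  |
| elm | 0.20 M | 0.20 M | 0.22 M | run made earlier |  |
| flask | 0.10 M | 0.10 M | 0.220 M |  | 15 d |

- larch (time / d: left-handed substrate / %, left-handed product / %, side product / %): 2.50: 0.7, 38.9, 56.2; 5.00: 0, 38.7, 56.0; 8.00: 1.3, 38.3, 57.1; 10.0: 0.2, 39.4, 55.3; 12.0: 0, 39.2, 55.2; 15.0: 0.2, 39.2, 55.0
- elm (time / d: left-handed substrate / %, left-handed product / %, side product / %): 1.04: 1.2, 30.6, 63.2; 3.00: 0.2, 29.4, 68.6; 5.00: 2.1, 30.8, 67.5; 8.00: 0, 28.4, 68.5; 12.0: 1.2, 28.2, 68.4; 15.0: 0, 27.8, 67.5

(each reading ± 1 percentage point)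

- partner is single-handed; left-handed substrate and right-handed substrate are mirror images of each other, charged as a racemate, each of them at the stated concentration
- given per volume of solution although it is solid: solid reagent
- the numbers in the tables scatter by 1 percentage point (one standard deviation)
- at the start none of the solid reagent is in solution
- the reaction counts as stopped when no species that holds the left-handed substrate and right-handed substrate together changes by six tenths of a point or more over the second half of the time
- the handed part of partner does not stay in what it makes, so the products of the two hands are mirror images too
- what has gone into achiral form counts as reacted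

- which holds at 15 d: what has brought the reaction to rest, or that it has not come to rest (for what has run out or reacted, a solid counts together with what of it has only dissolved) (it is still moving / forward and back rates have come level / the partner has run out first / all of the left-handed substrate has reacted)
- share of the left-handed substrate and right-handed substrate together used up at 15 d
- left-handed product at 15 d, in percent of the left-handed substrate and right-handed substrate together charged
- side product at 15 d, in percent of the left-handed substrate and right-handed substrate together charged

The trap in this flask is to copy the left-handed product share of larch, its nearest simulated run, since both hold the same solid reagent and larch rests with the left-handed substrate at about zero; but c(left-handed substrate) in the flask is twice that in larch, and elm, at higher charge, ends lower. In both runs the left-handed substrate reads no more than 2.1% at any reading, so the left-handed product share at the end can be read as a split of that substrate, a ratio under kinetic control as far as these readings show. Averaged over their six readings, with the scatter those carry, larch gives 0.284 and elm 0.712. A straight line in c(left-handed substrate), with c(right-handed substrate) rising equally beside it and the solid reagent held at 0.220 M, then puts the flask at an estimated 0.427, the leak ratio: the left-handed half of the charge not found as left-handed product, divided by the left-handed product. So this reckoning expects 35.0% left-handed product.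

The forecast gives all of the left-handed substrate has reacted, with conversion 99.5% (95% to 100%), left-handed product 34.7% (32.5% to 36.5%) and side product 61% (58.5% to 63.5%), on the ground that “the leak grows with concentration”; its product lies slightly below the reckoning above.

The flask gives 35.0% left-handed product, 60.7% side product and 100% conversion, the outcome being: all of the left-handed substrate has reacted. Of the charged partner, 64% is still there, solid or dissolved, at 15.0 d.

    partner + left-handed substrate → left-handed product (k = 0.0120 M⁻¹ s⁻¹)
    partner + right-handed substrate → right-handed product (k = 1.00 × 10⁻⁴ M⁻¹ s⁻¹)
    left-handed substrate ⇌ achiral form (K = 0.820, k = 2.10 × 10⁻⁵ s⁻¹)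
    right-handed substrate ⇌ achiral form (K = 0.820, k = 2.10 × 10⁻⁵ s⁻¹)
    achiral form → waste (k = 6.10 × 10⁻⁶ s⁻¹)
    solid reagent ⇌ partner, rate k6*(cs6 - [partner]) while solid is left; crystals form when [partner] > cs6 (solubility = 49.0 mM, k = 5.50 × 10⁻⁵ s⁻¹)
    achiral form → side product (k = 0.00250 s⁻¹)

The neighbour flask with a quarter of the solid reagent, 0.055 M, and the same substrates gives 27.1% left-handed product, so its leak ratio is 0.845, above the 0.427 reckoned for the flask, with 0% of its solid reagent left.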